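**Plan**
1. Retrosynthetic cuts, in order: the O–C(sp2) bond of the alkylidene oxolane (back to a ring alkyne and a ring carbinol); the bond between the ring CH2 and the isopropylidene-bearing α-carbon of the ketone (opens the 14-membered carbocycle to a vinyl group and an alkenyl bromide); the bond from that α-carbon to the carbonyl carbon; the CH2–alkyne bond beside the acetoxy carbon; last the trisubstituted alkene, the carbinol and the methyl-bearing centre of a C9 enyne diol.
2. Forward: crotonaldehyde is built into the C9 enyne diol (steps 1–5), joined to 2-methylglycidyl tosylate and homologated to the linalyl-type acetate (6–9), taken to the epoxy aldehyde and the alkenyl bromide (10–13); the 14-membered ring is closed by sp3–sp2 coupling (14); the ketone and then the oxolane (transannular hydroalkoxylation of the ring alkyne) follow (15–17).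
3. Enabling feature: in the 14-membered ring the ketone α-carbon is alkenyl and its exocyclic partner is CMe2, so an alkenyl bromide there has no geometry to control; the ring CH2CH2 leading to the quaternary acetoxy carbon is the anti-Markovnikov hydroboration image of a vinyl group.
4. Stereochemistry: acetoxy carbon from (R)-2-methylglycidol; ring-methyl centre by catalyst-controlled conjugate alkynylation; oxolane carbinol by catalyst-controlled propargylation; both oxirane centres by Sharpless epoxidation with L-(+)-tartrate; (Z)-enol ether by anti oxyauration; the temporary carbinol at the future ketone carbon is carried as both epimers.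

Key step: step 14

Assumption: the facial sense of the two catalyst-controlled additions (steps 1 and 2) is taken to follow the ligand and acid enantiomers named; the antipode would be used if a trial run showed the opposite sense.

Abbreviations: TIPS = triisopropylsilyl, TBS = tert-butyldimethylsilyl, TES = triethylsilyl, Ts = 4-methylbenzenesulfonyl.

**Step 1**
Reactants: 1 (E)-but-2-enal; 2 ethynyl(triisopropyl)silane
Product: 3 (3S)-3-methyl-5-(TIPS)pent-4-ynal
Conditions: [Rh(OAc)(C2H4)2]2 (2.5 mol%), (R)-DTBM-SEGPHOS (6 mol%), MeOH, 40 °C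
Reagents that add atoms: none
Why: Rhodium-catalysed asymmetric conjugate alkynylation of an enal should apply because the bulky silylalkyne resists dimerisation and the alkynylrhodium intermediate adds 1,4; the chiral bisphosphine selects the enal face and thereby sets the methyl-bearing stereocentre as (S).

**Step 2**
Reactants: 3 (3S)-3-methyl-5-(TIPS)pent-4-ynal; 4 allenylboronic acid pinacol ester
Product: 6 (4R,6S)-6-methyl-8-(TIPS)octa-1,7-diyn-4-ol, via pinacol borate ester 5 (not isolated)
Conditions: (S)-TRIP [(S)-3,3'-bis(2,4,6-triisopropylphenyl)-1,1'-binaphthyl-2,2'-diyl hydrogen phosphate] (10 mol%), 4 Å molecular sieves, toluene, 0 °C; aqueous NaHCO3 work-up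
Reagents that add atoms: none
Why: Chiral phosphoric acid catalysed allenylboration of an aldehyde (asymmetric propargylation) proceeds through a closed six-membered SE2' transition state in which the acid binds the boronate oxygen and the formyl hydrogen, so the acid enantiomer sets the new carbinol centre as (4R) while the remote (6S) centre has little influence, and the minor C-4 epimer is a separable diastereomer.

**Step 3**
Reactants: 6 (4R,6S)-6-methyl-8-(TIPS)octa-1,7-diyn-4-ol
Product: 8 (2E,5R,7S)-3,7-dimethyl-9-(TIPS)non-2-en-8-yne-1,5-diol, via alkenylalane 7 (not isolated)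
Conditions: AlMe3 (4 equiv), Cp2ZrCl2 (0.25 equiv), CH2Cl2, 0 °C → rt; evaporate; THF, n-BuLi, −78 °C; (CH2O)n, rt; aqueous potassium sodium tartrate
Reagents that add atoms: trimethylaluminium, C[Al](C)C; paraformaldehyde (as formaldehyde), C=O
Why: Zirconium-catalysed Negishi carboalumination: the hydroxyl is masked in the flask as its dimethylaluminium alkoxide, Me–Al adds syn to the terminal alkyne with methyl on the internal carbon while the hindered silylalkyne is inert, and after activation with n-BuLi the alkenyl–aluminium bond is hydroxymethylated by formaldehyde with retention, which fixes the (E)-trisubstituted alkene (no stereocentre is formed).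

**Step 4**
Reactants: 8 (2E,5R,7S)-3,7-dimethyl-9-(TIPS)non-2-en-8-yne-1,5-diol
Product: 9 (2E,5R,7S)-3,7-dimethylnon-2-en-8-yne-1,5-diol
Conditions: Bu4NF, THF, 0 °C → rt
Reagents that add atoms: none
Why: Fluoride-induced protodesilylation cleaves the C(sp)–Si bond and frees the terminal alkyne needed for the fragment union, and the free diol is inert to fluoride.

**Step 5**
Reactants: 9 (2E,5R,7S)-3,7-dimethylnon-2-en-8-yne-1,5-diol
Product: 10 (2E,5R,7S)-1,5-bis(TBS-oxy)-3,7-dimethylnon-2-en-8-yne
Conditions: TBSCl (2.5 equiv), imidazole, DMF, rt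
Reagents that add atoms: tert-butyl(chloro)dimethylsilane, CC(C)(C)[Si](C)(C)Cl
Why: Standard silyl ether formation with the silyl chloride and imidazole protects the primary allylic and the secondary hydroxyl, the alkyne C–H being untouched under these weakly basic conditions.

**Step 6**
Reactants: 11 (R)-2-methylglycidol
Product: 12 (S)-(2-methyloxiran-2-yl)methyl 4-methylbenzenesulfonate
Conditions: TsCl, Et3N, DMAP (cat.), CH2Cl2, 0 °C
Reagents that add atoms: 4-methylbenzenesulfonyl chloride, Cc1ccc(cc1)S(Cl)(=O)=O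
Why: Sulfonylation of the primary hydroxyl turns it into the leaving group needed in step 7 without touching the oxirane or its quaternary stereocentre, which comes from the chiral pool.

**Step 7**
Reactants: 10 (2E,5R,7S)-1,5-bis(TBS-oxy)-3,7-dimethylnon-2-en-8-yne; 12 (S)-(2-methyloxiran-2-yl)methyl 4-methylbenzenesulfonate
Product: 15 (2S)-2-[(4S,6R,8E)-6,10-bis(TBS-oxy)-4,8-dimethyldec-8-en-2-yn-1-yl]-2-methyloxirane, via lithium acetylide 13 (not isolated), via hydroxy tosylate 14 (not isolated)
Conditions: n-BuLi, THF, −78 °C; BF3·OEt2, then 12, −78 °C; then K2CO3, MeOH, rt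
Reagents that add atoms: none
Why: Lewis-acid-assisted SN2 opening of a 2,2-disubstituted oxirane by a lithium acetylide occurs at the unsubstituted ring carbon, and base then closes a new oxirane by 3-exo-tet attack of the tertiary alkoxide on the neighbouring tosylate, so no bond to the quaternary centre is broken and its configuration is kept.

**Step 8**
Reactants: 15 (2S)-2-[(4S,6R,8E)-6,10-bis(TBS-oxy)-4,8-dimethyldec-8-en-2-yn-1-yl]-2-methyloxirane
Product: 17 (3S,7S,9R,11E)-9,13-bis(TBS-oxy)-3,7,11-trimethyltrideca-1,11-dien-5-yn-3-ol, via sulfonium alkoxide betaine 16 (not isolated)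
Conditions: Me3S+ I− (5 equiv), n-BuLi (4.8 equiv), THF, −10 °C → rt
Reagents that add atoms: trimethylsulfonium iodide, C[S+](C)C.[I-]
Why: Excess dimethylsulfonium methylide converts a terminal oxirane into the one-carbon-homologated allylic alcohol: the ylide opens the ring at CH2 and a second equivalent induces loss of dimethyl sulfide from the resulting sulfonium alkoxide, which gives the vinyl carbinol with the quaternary centre unchanged.

**Step 9**
Reactants: 17 (3S,7S,9R,11E)-9,13-bis(TBS-oxy)-3,7,11-trimethyltrideca-1,11-dien-5-yn-3-ol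
Product: 18 (3S,7S,9R,11E)-9,13-bis(TBS-oxy)-3,7,11-trimethyltrideca-1,11-dien-5-yn-3-yl acetate
Conditions: Ac2O, DMAP, Et3N, CH2Cl2, rt
Reagents that add atoms: acetic anhydride, CC(=O)OC(C)=O
Why: DMAP-catalysed acetylation of the only free hydroxyl gives the tertiary acetate; the hindered tertiary alcohol should react slowly but cleanly with excess anhydride.

**Step 10**
Reactants: 18 (3S,7S,9R,11E)-9,13-bis(TBS-oxy)-3,7,11-trimethyltrideca-1,11-dien-5-yn-3-yl acetate
Product: 19 (3S,7S,9R,11E)-9-(TBS-oxy)-13-hydroxy-3,7,11-trimethyltrideca-1,11-dien-5-yn-3-yl acetate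
Conditions: HF·pyridine, pyridine, THF, 0 °C
Reagents that add atoms: none
Why: Buffered HF·pyridine cleaves the unhindered primary allylic silyl ether much faster than the secondary one (selective desilylation) and is too weakly acidic to ionise the tertiary allylic acetate.

**Step 11**
Reactants: 19 (3S,7S,9R,11E)-9-(TBS-oxy)-13-hydroxy-3,7,11-trimethyltrideca-1,11-dien-5-yn-3-yl acetate
Product: 20 (3S,7S,9R)-9-(TBS-oxy)-10-[(2S,3S)-3-(hydroxymethyl)-2-methyloxiran-2-yl]-3,7-dimethyldec-1-en-5-yn-3-yl acetate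
Conditions: Ti(OiPr)4, L-(+)-diethyl tartrate, t-BuOOH, 4 Å molecular sieves, CH2Cl2, −20 °C
Reagents that add atoms: tert-butyl hydroperoxide, CC(C)(C)OO
Why: Sharpless asymmetric epoxidation is directed by the primary allylic hydroxyl, so only this alkene reacts, and with L-(+)-diethyl tartrate an (E)-3-methylalk-2-en-1-ol of the geraniol type gives the (2S,3S)-epoxy alcohol, which sets both oxirane stereocentres by reagent control.

**Step 12**
Reactants: 20 (3S,7S,9R)-9-(TBS-oxy)-10-[(2S,3S)-3-(hydroxymethyl)-2-methyloxiran-2-yl]-3,7-dimethyldec-1-en-5-yn-3-yl acetate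
Product: 21 (3S,7S,9R)-9-(TBS-oxy)-10-[(2S,3R)-3-formyl-2-methyloxiran-2-yl]-3,7-dimethyldec-1-en-5-yn-3-yl acetate
Conditions: Dess–Martin periodinane, NaHCO3, CH2Cl2, 0 °C → rt
Reagents that add atoms: none
Why: Dess–Martin oxidation under bicarbonate buffering converts the primary epoxy alcohol into the aldehyde without opening the oxirane or epimerising its α-carbon.

**Step 13**
Reactants: 21 (3S,7S,9R)-9-(TBS-oxy)-10-[(2S,3R)-3-formyl-2-methyloxiran-2-yl]-3,7-dimethyldec-1-en-5-yn-3-yl acetate; 22 1,1-dibromo-2-methylprop-1-ene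
Product: 25 (3S,7S,9R)-10-[(2S,3S)-3-{2-bromo-3-methyl-1-(TES-oxy)but-2-en-1-yl}-2-methyloxiran-2-yl]-9-(TBS-oxy)-3,7-dimethyldec-1-en-5-yn-3-yl acetate (both epimers at the TES-oxy carbon), via bromo-lithio carbenoid 23 (not isolated), via lithium alkoxide 24 (not isolated)
Conditions: 22, n-BuLi, THF/Et2O/pentane, −110 °C; then 21, −110 → −90 °C; then Et3SiCl, −90 → 0 °C
Reagents that add atoms: chlorotriethylsilane, CC[Si](Cl)(CC)CC
Why: Bromine–lithium exchange on the gem-dibromoalkene gives an α-bromo alkenyllithium carbenoid that is persistent below −100 °C and adds to the aldehyde far faster than to the acetate (1,2-addition), and the lithium alkoxide is silylated in the flask; the new carbinol centre forms as both epimers, which is immaterial because step 16 turns it into the ketone.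

**Step 14**
Reactants: 25 (3S,7S,9R)-10-[(2S,3S)-3-{2-bromo-3-methyl-1-(TES-oxy)but-2-en-1-yl}-2-methyloxiran-2-yl]-9-(TBS-oxy)-3,7-dimethyldec-1-en-5-yn-3-yl acetate
Product: 27 (1R,5S,7R,9S,10S)-7-(TBS-oxy)-9,10-epoxy-1,5,9-trimethyl-12-(propan-2-ylidene)-11-(TES-oxy)cyclotetradec-3-yn-1-yl acetate (both C-11 epimers), via B-alkyl-9-BBN 26 (not isolated)
Conditions: 9-BBN, THF, 0 °C → rt; then slow addition (syringe pump) to Pd(OAc)2 (15 mol%), SPhos (2-dicyclohexylphosphino-2',6'-dimethoxybiphenyl, 30 mol%), aqueous K3PO4, THF, 60 °C, about 2 mM final concentration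
Reagents that add atoms: none
Why: 9-BBN adds to the monosubstituted vinyl group of 25 with boron on the terminal carbon (its neighbour is quaternary), the internal alkyne and the tetrasubstituted bromoalkene reacting far more slowly, to give 26; zerovalent palladium formed from Pd(OAc)2 and SPhos inserts into the C–Br bond, the phosphate-activated borate transfers its primary alkyl group to divalent palladium, and reductive elimination forms the sp3–sp2 bond. The closest known reaction type is the B-alkyl Suzuki–Miyaura macrocyclisation of an alkenyl halide carrying a tethered alkyl-9-BBN. The one ring closed is the 14-membered carbocycle, by end-to-end cross-coupling (reductive elimination from a 15-membered palladacycle), favoured over oligomerisation by slow addition of 26 into the hot catalyst solution at high dilution and by the rigid alkyne and oxirane that restrict the tether. No stereocentre is formed and no alkene geometry is at stake, because the exocyclic partner of the coupled alkene carbon carries two identical methyl groups; the five existing stereocentres are not touched. The step needs the borane to leave the future carbonyl alone, which is secured by carrying that carbon as a silyl-protected carbinol, and it needs the tertiary acetate to be inert to zerovalent palladium, which is secured because hydroboration has already removed the allylic double bond.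

**Step 15**
Reactants: 27 (1R,5S,7R,9S,10S)-7-(TBS-oxy)-9,10-epoxy-1,5,9-trimethyl-12-(propan-2-ylidene)-11-(TES-oxy)cyclotetradec-3-yn-1-yl acetate
Product: 28 (1R,5S,7R,9S,10S)-9,10-epoxy-7,11-dihydroxy-1,5,9-trimethyl-12-(propan-2-ylidene)cyclotetradec-3-yn-1-yl acetate (both C-11 epimers)
Conditions: Bu4NF, AcOH, THF, 0 °C → rt
Reagents that add atoms: none
Why: Fluoride cleaves both silyl ethers (desilylation), and acetic acid buffering keeps the medium from becoming basic enough for acetate loss or epoxide migration.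

**Step 16**
Reactants: 28 (1R,5S,7R,9S,10S)-9,10-epoxy-7,11-dihydroxy-1,5,9-trimethyl-12-(propan-2-ylidene)cyclotetradec-3-yn-1-yl acetate
Product: 29 (1R,5S,7R,9S,10R)-9,10-epoxy-7-hydroxy-1,5,9-trimethyl-11-oxo-12-(propan-2-ylidene)cyclotetradec-3-yn-1-yl acetate
Conditions: activated MnO2 (excess), CH2Cl2, rt
Reagents that add atoms: none
Why: Activated MnO2 oxidises allylic alcohols selectively, so the hydroxyl next to the isopropylidene alkene becomes the cross-conjugated ketone while the saturated ring carbinol stays free, and the epimeric centre is erased.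

**Step 17**
Reactants: 29 (1R,5S,7R,9S,10R)-9,10-epoxy-7-hydroxy-1,5,9-trimethyl-11-oxo-12-(propan-2-ylidene)cyclotetradec-3-yn-1-yl acetate
Product: 30 (1R,3Z,5S,7R,9S,10R)-4,7:9,10-diepoxy-1,5,9-trimethyl-11-oxo-12-(propan-2-ylidene)cyclotetradec-3-en-1-yl acetate (CNP0162736.1)
Conditions: AuCl (10 mol%), K2CO3 (10 mol%), MeCN, rt
Reagents that add atoms: none
Why: Gold-catalysed alkynol cycloisomerisation (transannular hydroalkoxylation): π-activation of the ring alkyne triggers 5-exo-dig anti attack of the ring hydroxyl on the alkyne carbon next to the methyl-bearing centre, which closes the oxolane, and protodeauration with retention places the ring oxygen and the new vinylic hydrogen trans, which is the (Z)-enol ether of the target; both oxolane stereocentres are already fixed (trans) and the carbonate additive suppresses acid-induced migration of the exocyclic double bond.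

**Compound list** (macrocycles are numbered from the acetoxy carbon, C-1, through the alkyne carbons C-3 and C-4; the carbinol carbon that later becomes the ketone is left undefined in the SMILES of 24–28 because both epimers are carried)

1 | (E)-but-2-enal | C/C=C/C=O | starting material
2 | ethynyl(triisopropyl)silane | C#C[Si](C(C)C)(C(C)C)C(C)C | starting material
3 | (3S)-3-methyl-5-(TIPS)pent-4-ynal | O=CC[C@H](C)C#C[Si](C(C)C)(C(C)C)C(C)C | intermediate
4 | allenylboronic acid pinacol ester | C=C=CB1OC(C)(C)C(C)(C)O1 | starting material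
5 | pinacol borate ester of 6 | C#CC[C@H](OB1OC(C)(C)C(C)(C)O1)C[C@H](C)C#C[Si](C(C)C)(C(C)C)C(C)C | intermediate
6 | (4R,6S)-6-methyl-8-(TIPS)octa-1,7-diyn-4-ol | C#CC[C@H](O)C[C@H](C)C#C[Si](C(C)C)(C(C)C)C(C)C | intermediate
7 | (E)-alkenyl(dimethyl)alane from 6, hydroxyl as dimethylaluminium alkoxide | C[Al](C)/C=C(\C)C[C@H](O[Al](C)C)C[C@H](C)C#C[Si](C(C)C)(C(C)C)C(C)C | intermediate
8 | (2E,5R,7S)-3,7-dimethyl-9-(TIPS)non-2-en-8-yne-1,5-diol | OC/C=C(\C)C[C@H](O)C[C@H](C)C#C[Si](C(C)C)(C(C)C)C(C)C | intermediate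
9 | (2E,5R,7S)-3,7-dimethylnon-2-en-8-yne-1,5-diol | OC/C=C(\C)C[C@H](O)C[C@H](C)C#C | intermediate
10 | (2E,5R,7S)-1,5-bis(TBS-oxy)-3,7-dimethylnon-2-en-8-yne | CC(C)(C)[Si](C)(C)OC/C=C(\C)C[C@H](O[Si](C)(C)C(C)(C)C)C[C@H](C)C#C | intermediate
11 | (R)-2-methylglycidol | C[C@@]1(CO)CO1 | starting material
12 | (S)-(2-methyloxiran-2-yl)methyl 4-methylbenzenesulfonate | C[C@@]1(COS(=O)(=O)c2ccc(C)cc2)CO1 | intermediate
13 | lithium acetylide of 10 | [Li]C#C[C@@H](C)C[C@@H](O[Si](C)(C)C(C)(C)C)C/C(C)=C/CO[Si](C)(C)C(C)(C)C | intermediate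
14 | (2S,6S,8R,10E)-8,12-bis(TBS-oxy)-2-hydroxy-2,6,10-trimethyldodec-10-en-4-yn-1-yl 4-methylbenzenesulfonate | C[C@@](O)(COS(=O)(=O)c1ccc(C)cc1)CC#C[C@@H](C)C[C@@H](O[Si](C)(C)C(C)(C)C)C/C(C)=C/CO[Si](C)(C)C(C)(C)C | intermediate
15 | (2S)-2-[(4S,6R,8E)-6,10-bis(TBS-oxy)-4,8-dimethyldec-8-en-2-yn-1-yl]-2-methyloxirane | C[C@@]1(CO1)CC#C[C@@H](C)C[C@@H](O[Si](C)(C)C(C)(C)C)C/C(C)=C/CO[Si](C)(C)C(C)(C)C | intermediate
16 | γ-oxido dimethylsulfonium betaine from 15 | C[C@@]([O-])(CC[S+](C)C)CC#C[C@@H](C)C[C@@H](O[Si](C)(C)C(C)(C)C)C/C(C)=C/CO[Si](C)(C)C(C)(C)C | intermediate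
17 | (3S,7S,9R,11E)-9,13-bis(TBS-oxy)-3,7,11-trimethyltrideca-1,11-dien-5-yn-3-ol | C[C@@](O)(C=C)CC#C[C@@H](C)C[C@@H](O[Si](C)(C)C(C)(C)C)C/C(C)=C/CO[Si](C)(C)C(C)(C)C | intermediate
18 | (3S,7S,9R,11E)-9,13-bis(TBS-oxy)-3,7,11-trimethyltrideca-1,11-dien-5-yn-3-yl acetate | CC(=O)O[C@](C)(C=C)CC#C[C@@H](C)C[C@@H](O[Si](C)(C)C(C)(C)C)C/C(C)=C/CO[Si](C)(C)C(C)(C)C | intermediate
19 | (3S,7S,9R,11E)-9-(TBS-oxy)-13-hydroxy-3,7,11-trimethyltrideca-1,11-dien-5-yn-3-yl acetate | CC(=O)O[C@](C)(C=C)CC#C[C@@H](C)C[C@@H](O[Si](C)(C)C(C)(C)C)C/C(C)=C/CO | intermediate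
20 | (3S,7S,9R)-9-(TBS-oxy)-10-[(2S,3S)-3-(hydroxymethyl)-2-methyloxiran-2-yl]-3,7-dimethyldec-1-en-5-yn-3-yl acetate | CC(=O)O[C@](C)(C=C)CC#C[C@@H](C)C[C@@H](O[Si](C)(C)C(C)(C)C)C[C@]1(C)O[C@H]1CO | intermediate
21 | (3S,7S,9R)-9-(TBS-oxy)-10-[(2S,3R)-3-formyl-2-methyloxiran-2-yl]-3,7-dimethyldec-1-en-5-yn-3-yl acetate | CC(=O)O[C@](C)(C=C)CC#C[C@@H](C)C[C@@H](O[Si](C)(C)C(C)(C)C)C[C@]1(C)O[C@H]1C=O | intermediate
22 | 1,1-dibromo-2-methylprop-1-ene | CC(C)=C(Br)Br | starting material
23 | (1-bromo-2-methylprop-1-en-1-yl)lithium | CC(C)=C(Br)[Li] | intermediate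
24 | lithium alkoxide from addition of 23 to 21 | CC(=O)O[C@](C)(C=C)CC#C[C@@H](C)C[C@@H](O[Si](C)(C)C(C)(C)C)C[C@]1(C)O[C@H]1C(O[Li])C(Br)=C(C)C | intermediate
25 | (3S,7S,9R)-10-[(2S,3S)-3-{2-bromo-3-methyl-1-(TES-oxy)but-2-en-1-yl}-2-methyloxiran-2-yl]-9-(TBS-oxy)-3,7-dimethyldec-1-en-5-yn-3-yl acetate | CC(=O)O[C@](C)(C=C)CC#C[C@@H](C)C[C@@H](O[Si](C)(C)C(C)(C)C)C[C@]1(C)O[C@H]1C(O[Si](CC)(CC)CC)C(Br)=C(C)C | intermediate
26 | B-alkyl-9-borabicyclo[3.3.1]nonane from 25 (boron on the former terminal vinyl carbon) | CC(=O)O[C@](C)(CCB1C2CCCC1CCC2)CC#C[C@@H](C)C[C@@H](O[Si](C)(C)C(C)(C)C)C[C@]1(C)O[C@H]1C(O[Si](CC)(CC)CC)C(Br)=C(C)C | intermediate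
27 | (1R,5S,7R,9S,10S)-7-(TBS-oxy)-9,10-epoxy-1,5,9-trimethyl-12-(propan-2-ylidene)-11-(TES-oxy)cyclotetradec-3-yn-1-yl acetate | CC(=O)O[C@@]1(C)CC#C[C@@H](C)C[C@@H](O[Si](C)(C)C(C)(C)C)C[C@]2(C)O[C@H]2C(O[Si](CC)(CC)CC)C(=C(C)C)CC1 | intermediate
28 | (1R,5S,7R,9S,10S)-9,10-epoxy-7,11-dihydroxy-1,5,9-trimethyl-12-(propan-2-ylidene)cyclotetradec-3-yn-1-yl acetate | CC(=O)O[C@@]1(C)CC#C[C@@H](C)C[C@@H](O)C[C@]2(C)O[C@H]2C(O)C(=C(C)C)CC1 | intermediate
29 | (1R,5S,7R,9S,10R)-9,10-epoxy-7-hydroxy-1,5,9-trimethyl-11-oxo-12-(propan-2-ylidene)cyclotetradec-3-yn-1-yl acetate | CC(=O)O[C@@]1(C)CC#C[C@@H](C)C[C@@H](O)C[C@]2(C)O[C@H]2C(=O)C(=C(C)C)CC1 | intermediate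
30 | (1R,3Z,5S,7R,9S,10R)-4,7:9,10-diepoxy-1,5,9-trimethyl-11-oxo-12-(propan-2-ylidene)cyclotetradec-3-en-1-yl acetate (CNP0162736.1) | CC(=O)O[C@@]1(C)C/C=C2\O[C@H](C[C@@H]2C)C[C@]2(C)O[C@H]2C(=O)C(=C(C)C)CC1 | target

**Step count and risks**

Total steps: 17. Longest linear sequence: 16 steps (steps 1–5 and 7–17; step 6 is the side branch).

Steps most likely to fail:

Step 14. Oxidative addition into the hindered tetrasubstituted alkenyl bromide may be slow compared with protodeboronation and intermolecular coupling, so that reduced and oligomeric material forms instead of the ring. The fallback sets out from 25 and returns at 27, and it replaces boron by zinc. Hydroboration of 25 to 26 followed by oxidation (NaBO3) would give the primary alcohol F1. Appel iodination (I2, PPh3, imidazole) would give the primary iodide F2. Zinc insertion (Zn dust, LiCl, THF) would give the alkylzinc iodide F3, which would be added slowly to Pd(OAc)2 and SPhos in THF so that an intramolecular Negishi coupling closes the same bond and gives 27.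

Step 17. The hydroxyl may add in the 6-endo sense, or the exocyclic enol ether may migrate into the oxolane ring or take up a second nucleophile while the π-acid is present. The fallback sets out from 29 and returns at 30. Iodoetherification of 29 with N-iodosuccinimide and NaHCO3 in MeCN would give, by anti addition, the (E)-iodo enol ether F4, which cannot tautomerise. Palladium-catalysed hydrodeiodination with retention (Pd(OAc)2, PPh3, HCO2H, Et3N, DMF) would then give 30.

Step 2. Facial discrimination by the chiral acid may be poor for an unbranched aliphatic aldehyde, which would lower the diastereomeric purity at the carbinol. The fallback sets out from 3 and returns at 6. Uncatalysed addition of allenylmagnesium bromide to 3 would give both carbinol epimers, which are diastereomers and would be separated. The unwanted (4S,6S)-alcohol F5 would be inverted by Mitsunobu esterification (4-nitrobenzoic acid, PPh3, diisopropyl azodicarboxylate) to the (4R)-4-nitrobenzoate F6, and methanolysis (K2CO3, MeOH) would give 6.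

**Further compounds**
F1 | step 14 | (3S,7S,9R)-10-[(2S,3S)-3-{2-bromo-3-methyl-1-(TES-oxy)but-2-en-1-yl}-2-methyloxiran-2-yl]-9-(TBS-oxy)-1-hydroxy-3,7-dimethyldec-5-yn-3-yl acetate | CC(=O)O[C@](C)(CCO)CC#C[C@@H](C)C[C@@H](O[Si](C)(C)C(C)(C)C)C[C@]1(C)O[C@H]1C(O[Si](CC)(CC)CC)C(Br)=C(C)C
F2 | step 14 | the corresponding 1-iodide of F1 | CC(=O)O[C@](C)(CCI)CC#C[C@@H](C)C[C@@H](O[Si](C)(C)C(C)(C)C)C[C@]1(C)O[C@H]1C(O[Si](CC)(CC)CC)C(Br)=C(C)C
F3 | step 14 | alkylzinc iodide from F2 | CC(=O)O[C@](C)(CC[Zn]I)CC#C[C@@H](C)C[C@@H](O[Si](C)(C)C(C)(C)C)C[C@]1(C)O[C@H]1C(O[Si](CC)(CC)CC)C(Br)=C(C)C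
F4 | step 17 | (1R,3E,5S,7R,9S,10R)-4,7:9,10-diepoxy-3-iodo-1,5,9-trimethyl-11-oxo-12-(propan-2-ylidene)cyclotetradec-3-en-1-yl acetate | CC(=O)O[C@@]1(C)C/C(I)=C2\O[C@H](C[C@@H]2C)C[C@]2(C)O[C@H]2C(=O)C(=C(C)C)CC1
F5 | step 2 | (4S,6S)-6-methyl-8-(TIPS)octa-1,7-diyn-4-ol | C#CC[C@@H](O)C[C@H](C)C#C[Si](C(C)C)(C(C)C)C(C)C
F6 | step 2 | (4R,6S)-6-methyl-8-(TIPS)octa-1,7-diyn-4-yl 4-nitrobenzoate | C#CC[C@H](OC(=O)c1ccc(cc1)[N+](=O)[O-])C[C@H](C)C#C[Si](C(C)C)(C(C)C)C(C)C
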